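## Retrosynthetic overview
1. The target is 7-O-methylrobustaflavone (genkwanin C3' bonded to apigenin C6''). It comes from its 4',7'',4'''-tribenzyl ether by a final neutral hydrogenolysis, which leaves the 7-OMe and the 6-aryl pattern untouched.
2. Pyranone ring C of the genkwanin unit is cut to a biaryl aldehyde plus 2',6'-dihydroxy-4'-methoxyacetophenone (one-pot aldol, oxa-Michael, dehydrogenation).
3. The key cut is the C3'–C6'' biaryl bond. Both carbons lie ortho to a phenolic oxygen and are innate nucleophiles (a hidden 1,4-dioxygen pattern). C3' is therefore inverted to an aryl-cation (aromatic enolonium) equivalent, an aryllead triacetate, and is delivered to C6'' from the free 5''-OH by ligand coupling.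
4. The aryllead comes from an arylstannane, made from 4-(benzyloxy)-3-bromobenzaldehyde. The nucleophile comes from apigenin by selective 7,4'-dibenzylation.
5. Ring order: all three rings of the apigenin unit are bought intact. Rings B and A of the genkwanin unit arrive with the bromoaldehyde and the acetophenone. The only ring built is ring C of the genkwanin unit, after the biaryl bond.

Assumption: the SMILES has no stereocentre and no axis descriptor. The 3'–6'' axis carries only OH/OH/OH/H in its ortho positions and is taken as freely equilibrating at room temperature, so no enantiocontrol is needed.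

## Route

Step 1
Reactants: 1 apigenin (5,7-dihydroxy-2-(4-hydroxyphenyl)-4H-chromen-4-one)
Product: 2 7,4'-di-O-benzylapigenin (7-(benzyloxy)-2-[4-(benzyloxy)phenyl]-5-hydroxy-4H-chromen-4-one)
Conditions: BnBr (2.2 equiv), K2CO3 (2.5 equiv), DMF, 25 to 50 °C, 12 h
Reagents that add atoms: benzyl bromide, BrCc1ccccc1
Why: Williamson ether synthesis in which the acidic, unhindered 7-OH and 4'-OH are alkylated while the 5-OH, hydrogen-bonded to the C4 carbonyl, stays free under carbonate, leaving exactly the hydroxyl that must steer the key step.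

Step 2
Reactants: 3 4-(benzyloxy)-3-bromobenzaldehyde
Product: 4 4-(benzyloxy)-3-(tributylstannyl)benzaldehyde
Conditions: (Bu3Sn)2 (1.2 equiv), Pd(PPh3)4 (5 mol%), toluene, 110 °C, 16 h
Reagents that add atoms: hexabutylditin, CCCC[Sn](CCCC)(CCCC)[Sn](CCCC)(CCCC)CCCC
Why: Palladium-catalysed stannylation of an aryl bromide with a distannane (Kosugi–Migita–Stille type: oxidative addition, Sn–Sn transmetallation, reductive elimination) tolerates the aldehyde and the benzyl ether and puts tin exactly on the carbon ortho to oxygen.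

Step 3 (key step)
Reactants: 4 4-(benzyloxy)-3-(tributylstannyl)benzaldehyde; 2 7,4'-di-O-benzylapigenin
Product: 7 4-(benzyloxy)-3-{7-(benzyloxy)-2-[4-(benzyloxy)phenyl]-5-hydroxy-4-oxo-4H-chromen-6-yl}benzaldehyde, via aryllead triacetate 5 (not isolated), via aryloxylead diacetate 6 (not isolated)
Conditions: 4 (1.3 equiv), Pb(OAc)4 (1.25 equiv), Hg(OAc)2 (6 mol%), dry CHCl3, 40 °C, 3 h; then 2 (1.0 equiv), pyridine (4 equiv), 60 °C, 16 h
Reagents that add atoms: none
Why: Pinhey arylation, in which Hg(OAc)2-catalysed tin–lead exchange turns the innately nucleophilic carbon ortho to the benzyloxy group into an aryl-cation equivalent on tetravalent lead (5), the free 5-OH of 2 displaces one acetate to give 6, and ligand coupling with reductive loss of Pb(OAc)2 can only place the aryl group on the single open ortho carbon C6 (further activated by 7-OBn and the para ring oxygen), as 3,5-dialkoxyphenols and 4-hydroxycoumarins are known to react; the new axis forms without control and has no consequence.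

Step 4
Reactants: 7 biaryl aldehyde from step 3; 8 2',6'-dihydroxy-4'-methoxyacetophenone (1-(2,6-dihydroxy-4-methoxyphenyl)ethan-1-one)
Product: 11 4',7'',4'''-tri-O-benzyl-7-O-methylrobustaflavone, via chalcone 9 (not isolated), via flavanone 10 (not isolated)
Conditions: 8 (1.2 equiv), pyrrolidine (0.5 equiv), DMSO, 100 °C, 6 h; then I2 (10 mol%), 130 °C, 4 h
Reagents that add atoms: none
Why: Amine- and iodine-catalysed domino Claisen–Schmidt condensation, oxa-Michael addition and dehydrogenation, in which pyrrolidine activates the unhindered aldehyde as its iminium ion to give 9, either of the two equivalent ortho hydroxyls closes to racemic flavanone 10, and I2 in DMSO removes H2 across C2–C3 (the oxidation that turns naringenin into apigenin), so the transient C2 stereocentre is erased and the second hydroxyl ends as the chelated 5-OH.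

Step 5
Reactants: 11 4',7'',4'''-tri-O-benzyl-7-O-methylrobustaflavone
Product: 12 7-O-methylrobustaflavone (6-[2-hydroxy-5-(5-hydroxy-7-methoxy-4-oxo-4H-chromen-2-yl)phenyl]-5,7-dihydroxy-2-(4-hydroxyphenyl)-4H-chromen-4-one)
Conditions: H2 (1 atm), Pd/C (10 wt% Pd), THF/MeOH 1:1, 25 °C, 12 h
Reagents that add atoms: none
Why: Catalytic hydrogenolysis of aryl benzyl ethers is neutral, so the 7-OMe stays, no acid-driven Wessely–Moser 6-to-8 isomerisation can start, and the chromone C2–C3 double bonds are reduced far more slowly than the O–benzyl bonds break at 1 atm; no stereocentre is involved.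

## Compound list
1 | apigenin | O=c1cc(-c2ccc(O)cc2)oc2cc(O)cc(O)c12 | starting material
2 | 7,4'-di-O-benzylapigenin | O=c1cc(-c2ccc(OCc3ccccc3)cc2)oc2cc(OCc3ccccc3)cc(O)c12 | intermediate
3 | 4-(benzyloxy)-3-bromobenzaldehyde | O=Cc1ccc(OCc2ccccc2)c(Br)c1 | starting material
4 | 4-(benzyloxy)-3-(tributylstannyl)benzaldehyde | O=Cc1ccc(OCc2ccccc2)c([Sn](CCCC)(CCCC)CCCC)c1 | intermediate
5 | [2-(benzyloxy)-5-formylphenyl]lead triacetate | O=Cc1ccc(OCc2ccccc2)c([Pb](OC(C)=O)(OC(C)=O)OC(C)=O)c1 | intermediate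
6 | [2-(benzyloxy)-5-formylphenyl]{[7-(benzyloxy)-2-(4-(benzyloxy)phenyl)-4-oxo-4H-chromen-5-yl]oxy}lead diacetate | O=Cc1ccc(OCc2ccccc2)c([Pb](OC(C)=O)(OC(C)=O)Oc2c3c(=O)cc(-c4ccc(OCc5ccccc5)cc4)oc3cc(OCc3ccccc3)c2)c1 | intermediate
7 | 4-(benzyloxy)-3-{7-(benzyloxy)-2-[4-(benzyloxy)phenyl]-5-hydroxy-4-oxo-4H-chromen-6-yl}benzaldehyde | O=Cc1ccc(OCc2ccccc2)c(-c2c(OCc3ccccc3)cc3oc(-c4ccc(OCc5ccccc5)cc4)cc(=O)c3c2O)c1 | intermediate
8 | 2',6'-dihydroxy-4'-methoxyacetophenone | CC(=O)c1c(O)cc(OC)cc1O | starting material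
9 | (E)-1-(2,6-dihydroxy-4-methoxyphenyl)-3-(aryl)prop-2-en-1-one, where aryl is the benzaldehyde ring of 7 with its flavonyl substituent | COc1cc(O)c(C(=O)/C=C/c2ccc(OCc3ccccc3)c(-c3c(OCc4ccccc4)cc4oc(-c5ccc(OCc6ccccc6)cc5)cc(=O)c4c3O)c2)c(O)c1 | intermediate
10 | (±)-5-hydroxy-7-methoxyflavanone carrying 4'-OBn and the 3'-(7,4'-di-O-benzylapigenin-6-yl) group (racemic at C2) | COc1cc(O)c2C(=O)CC(c3ccc(OCc4ccccc4)c(-c4c(OCc5ccccc5)cc5oc(-c6ccc(OCc7ccccc7)cc6)cc(=O)c5c4O)c3)Oc2c1 | intermediate
11 | 4',7'',4'''-tri-O-benzyl-7-O-methylrobustaflavone | COc1cc(O)c2c(=O)cc(-c3ccc(OCc4ccccc4)c(-c4c(OCc5ccccc5)cc5oc(-c6ccc(OCc7ccccc7)cc6)cc(=O)c5c4O)c3)oc2c1 | intermediate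
12 | 7-O-methylrobustaflavone (CNP0277373.0) | COc1cc(O)c2c(=O)cc(-c3ccc(O)c(-c4c(O)cc5oc(-c6ccc(O)cc6)cc(=O)c5c4O)c3)oc2c1 | target

## Step count and risks
Total steps: 5. Longest linear sequence: 4 steps (1 → 2 → 7 → 11 → 12, or 3 → 4 → 7 → 11 → 12).

**Step 3 is the most likely to fail.** The 5-OH is chelated to the C4 carbonyl and may exchange onto lead slowly, so protodeplumbation of 5 or acetoxylation of ring A could take over.
- The fallback sets out from 2 and returns at 7.
- Compound 2 is iodinated ortho to the free 5-OH with BnMe3NICl2 and CaCO3 in CH2Cl2/MeOH at 25 °C. This gives 7-(benzyloxy)-2-[4-(benzyloxy)phenyl]-5-hydroxy-6-iodo-4H-chromen-4-one F1.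
- F1 is then joined to stannane 4 by a normal-polarity Stille cross-coupling (Pd2(dba)3, AsPh3, CuI, DMF, 80 °C) to give 7.

**Step 4 is second.** 2,6-Dihydroxyacetophenones are sluggish aldol donors, and hot I2/DMSO may iodinate C8'' or erode benzyl ethers.
- The fallback sets out from 7 (with 8) and returns at 11. It builds ring C by acyl transfer at the flavone oxidation level, with no oxidant.
- Pinnick oxidation (NaClO2, NaH2PO4, 2-methylbut-2-ene, t-BuOH/THF/H2O) gives 4-(benzyloxy)-3-{7-(benzyloxy)-2-[4-(benzyloxy)phenyl]-5-hydroxy-4-oxo-4H-chromen-6-yl}benzoic acid F2.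
- EDC·HCl and DMAP in CH2Cl2 acylate one of the two equivalent hydroxyls of 8, giving the 2-acetyl-3-hydroxy-5-methoxyphenyl ester F3.
- Baker–Venkataraman migration (KOH, pyridine, 50 °C) gives the 1-(2,6-dihydroxy-4-methoxyphenyl)-3-arylpropane-1,3-dione F4.
- Cyclodehydration (catalytic p-TsOH, toluene, 110 °C) gives 11.

**Step 5 is third.** Compounds 11 and 12 are poorly soluble, two benzyl ethers flank the axis, and long exposure can start to saturate C2–C3.
- The fallback sets out from 11 and returns at 12.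
- The reductive cleavage is replaced by Lewis-acid ionisation with a cation trap (BCl3, pentamethylbenzene, CH2Cl2, −78 to −40 °C).
- The unchelated 7-OMe survives this, and the temperature is too low for Wessely–Moser isomerisation.
- New compounds on the way: none F0.

## Further compounds
F1 | step 3 | 7-(benzyloxy)-2-[4-(benzyloxy)phenyl]-5-hydroxy-6-iodo-4H-chromen-4-one | O=c1cc(-c2ccc(OCc3ccccc3)cc2)oc2cc(OCc3ccccc3)c(I)c(O)c12
F2 | step 4 | 4-(benzyloxy)-3-{7-(benzyloxy)-2-[4-(benzyloxy)phenyl]-5-hydroxy-4-oxo-4H-chromen-6-yl}benzoic acid | O=C(O)c1ccc(OCc2ccccc2)c(-c2c(OCc3ccccc3)cc3oc(-c4ccc(OCc5ccccc5)cc4)cc(=O)c3c2O)c1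
F3 | step 4 | 2-acetyl-3-hydroxy-5-methoxyphenyl ester of F2 | CC(=O)c1c(O)cc(OC)cc1OC(=O)c1ccc(OCc2ccccc2)c(-c2c(OCc3ccccc3)cc3oc(-c4ccc(OCc5ccccc5)cc4)cc(=O)c3c2O)c1
F4 | step 4 | 1-(2,6-dihydroxy-4-methoxyphenyl)-3-(aryl)propane-1,3-dione, aryl as in F2 | COc1cc(O)c(C(=O)CC(=O)c2ccc(OCc3ccccc3)c(-c3c(OCc4ccccc4)cc4oc(-c5ccc(OCc6ccccc6)cc5)cc(=O)c4c3O)c2)c(O)c1
F0 | step 5 | none | none
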